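## Retrosynthetic overview

1. The C40 chain is cut at C11=C12 and C11'=C12' (two Wittig reactions), giving the acetylenic C15 phosphonium salt 20 (ring A), the C10 dialdehyde 25 and the 7',8'-dihydro C15 phosphonium salt 24 (ring B).
2. Both salts come from one enol triflate 17: Sonogashira coupling (C6–C7) with enynol 18 for ring A, B-alkyl Suzuki coupling (C6'–C7') with dienol 21 for ring B.
3. Triflate 17 comes from ketone 14, whose carbocycle is closed at C2–C3 by a strain-release homoaldol: the C6–C2 bond of the siloxycyclopropane aldehyde 12 opens onto the C3 aldehyde.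
4. Enabling feature: in ring A, C6 is the sp2 carbon that carries the alkynyl chain, so it can be a carbonyl. C2 is β to it through the fully substituted C1(CH3)2, and C3 is a carbinol carbon. C6–C1–C2 is therefore a latent 1-siloxy-2,2-dimethylcyclopropane (a ketone homoenolate) and C3 an aldehyde; the C1 gem-dimethyl group steers ring opening to C2 and, with a temporary C5 methyl stereocentre, fixes (3R).
5. Ring order: cyclopropane C6–C1–C2 (step 5), then the six-membered ring (step 7); one batch of 17 serves ring A and ring B, and no ring is formed later.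

Key step: step 7

Remark: carotenoid numbering is used for ring and chain atoms. Compounds 10, 11 and 12 are carried as both epimers at the cyclopropane carbinol carbon (it becomes the C6 carbonyl), so that centre is left undefined in their SMILES. Triflate 17 is divided between steps 10 and 13.

## Route

Step 1
Reactants: 1 (4R)-4-benzyl-3-propanoyl-1,3-oxazolidin-2-one; 2 allyl iodide
Product: 4 (4R)-4-benzyl-3-[(2S)-2-methylpent-4-enoyl]-1,3-oxazolidin-2-one, via sodium enolate 3 (not isolated)
Conditions: NaN(SiMe3)2, THF, −78 °C; then 2, −78 → −40 °C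
Reagents that add atoms: none
Why: Evans asymmetric alkylation, in which the chelated Z-enolate is allylated on the face opposite the benzyl group of the (R)-auxiliary, should set the (S)-methyl stereocentre (future C5, the temporary control element).

Step 2
Reactants: 4 (4R)-4-benzyl-3-[(2S)-2-methylpent-4-enoyl]-1,3-oxazolidin-2-one
Product: 5 (2S)-N-methoxy-N,2-dimethylpent-4-enamide
Conditions: MeNH(OMe)·HCl, AlMe3, CH2Cl2, −15 → 0 °C; aq. HCl
Reagents that add atoms: N,O-dimethylhydroxylamine hydrochloride, CNOC.Cl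
Why: Aluminium amide transamination (Weinreb amide formation) should cleave the exocyclic imide carbonyl without epimerisation and release the auxiliary.

Step 3
Reactants: 5 (2S)-N-methoxy-N,2-dimethylpent-4-enamide; 6 isopropenylmagnesium bromide
Product: 8 (4S)-2,4-dimethylhepta-1,6-dien-3-one, via bromomagnesium hemiaminal 7 (not isolated)
Conditions: THF, 0 °C; cold aq. NH4Cl
Reagents that add atoms: none
Why: Weinreb ketone synthesis, in which the chelated tetrahedral adduct prevents over-addition and conjugate addition, should give the isopropenyl ketone with the α'-stereocentre intact.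

Step 4
Reactants: 8 (4S)-2,4-dimethylhepta-1,6-dien-3-one
Product: 9 {[(4S)-2,4-dimethylhepta-2,6-dien-3-yl]oxy}dimethyl(phenyl)silane
Conditions: [(Ph3P)CuH]6 (cat.), PhMe2SiH, toluene, 0 °C → rt
Reagents that add atoms: dimethylphenylsilane, C[SiH](C)c1ccccc1
Why: Copper hydride-catalysed 1,4-hydrosilylation of the enone should give the tetrasubstituted silyl enol ether regiospecifically on the isopropylidene side, so that the stereocentre on the other α-carbon is never enolised and the isolated alkene is untouched.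

Step 5
Reactants: 9 {[(4S)-2,4-dimethylhepta-2,6-dien-3-yl]oxy}dimethyl(phenyl)silane
Product: 10 {[2,2-dimethyl-1-[(2S)-pent-4-en-2-yl]cyclopropyl]oxy}dimethyl(phenyl)silane (both epimers at the carbinol carbon)
Conditions: Et2Zn, CH2I2, CH2Cl2, 0 °C; pyridine, aq. NH4Cl
Reagents that add atoms: diiodomethane, ICI
Why: Simmons–Smith (Furukawa) cyclopropanation, whose electrophilic zinc carbenoid reacts with the electron-rich silyl enol ether much faster than with the monosubstituted alkene, should deliver the CH2 group that becomes C2, the new carbinol centre being inconsequential.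

Step 6
Reactants: 10 {[2,2-dimethyl-1-[(2S)-pent-4-en-2-yl]cyclopropyl]oxy}dimethyl(phenyl)silane
Product: 12 (3S)-3-{1-[dimethyl(phenyl)silyloxy]-2,2-dimethylcyclopropyl}butanal, via secondary ozonide 11 (not isolated)
Conditions: O3, CH2Cl2, −78 °C (indicator end point); then PPh3, −78 °C → rt
Reagents that add atoms: ozone, [O-][O+]=O
Why: Ozonolysis with reductive work-up should cleave only the terminal alkene to the aldehyde (future C3), since the siloxycyclopropane has no π bond to attack at −78 °C.

Step 7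
Reactants: 12 (3S)-3-{1-[dimethyl(phenyl)silyloxy]-2,2-dimethylcyclopropyl}butanal
Product: 14 (4R,6S)-4-hydroxy-2,2,6-trimethylcyclohexan-1-one, via trichlorotitanium alkoxide 13 (not isolated)
Conditions: TiCl4 (1.1 equiv), CH2Cl2, −78 → −40 °C; aq. NaHCO3
Reagents that add atoms: none
Why: Proposed new method: TiCl4 binds the aldehyde oxygen, and the siloxy-polarised C6–C2 σ bond of the cyclopropane, acting as a homo-enol silyl ether, attacks the activated C3 carbonyl from its CH2 terminus (front-side SE2), so that C2–C3 forms as C6–C2 breaks and the silyloxocarbenium ion at C6 loses PhMe2SiCl to unveil the ketone, the release of cyclopropane strain driving the step; prior titanation of the cyclopropane to a β-titanio ketone would converge on the same bond. The closest known reaction types are the TiCl4-mediated homoaldol (homo-Reformatsky) addition of 1-alkoxy-1-siloxycyclopropanes to aldehydes and the Lewis acid-promoted fragmentation of cyclopropanols onto tethered oxocarbenium ions that gives oxepan-4-ones, neither of which has closed a carbocycle onto a free aldehyde. The six-membered ring is closed in a 6-exo-trig mode at the aldehyde carbon, the three-membered ring being opened at its unsubstituted carbon. The new C3 stereocentre is controlled by the C5 methyl group: in the chair-like transition state the axial methyl of the C1 gem-dimethyl group forces both the C5 methyl and the titanium-bound C3 oxygen into equatorial positions, which should give the 3,5-cis ring and hence (3R) from (5S). The step needs cleavage of C6–C2 rather than C6–C1 and no loss of the C5 configuration before ring closure; the first is secured by the fully substituted C1, which shields its own cyclopropane bond and carries no hydrogen for enolisation or elimination, the second by the non-basic, low-temperature conditions under which C5 becomes α to a carbonyl only once the C–C bond exists.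

Step 8
Reactants: 14 (4R,6S)-4-hydroxy-2,2,6-trimethylcyclohexan-1-one
Product: 15 (4R,6S)-2,2,6-trimethyl-4-(triethylsilyloxy)cyclohexan-1-one
Conditions: Et3SiCl, imidazole, CH2Cl2, 0 °C
Reagents that add atoms: chlorotriethylsilane, CC[Si](Cl)(CC)CC
Why: Standard imidazole-mediated silylation should protect the secondary C3 hydroxyl for the enolate chemistry without touching the hindered ketone.

Step 9
Reactants: 15 (4R,6S)-2,2,6-trimethyl-4-(triethylsilyloxy)cyclohexan-1-one
Product: 17 (4R)-2,6,6-trimethyl-4-(triethylsilyloxy)cyclohex-1-en-1-yl trifluoromethanesulfonate, via lithium enolate 16 (not isolated)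
Conditions: LiN(i-Pr)2, THF, −78 → 0 °C; then PhNTf2, −78 → 0 °C; aq. NH4Cl
Reagents that add atoms: N-phenylbis(trifluoromethanesulfonimide), FC(F)(F)S(=O)(=O)N(c1ccccc1)S(=O)(=O)C(F)(F)F
Why: The ketone has a single enolisable hydrogen (C5–H), so deprotonation and O-triflation should give the C5=C6 enol triflate regiospecifically, erasing the temporary C5 stereocentre and leaving C3 untouched.

Step 10
Reactants: 17 (4R)-2,6,6-trimethyl-4-(triethylsilyloxy)cyclohex-1-en-1-yl trifluoromethanesulfonate; 18 (2E)-3-methylpent-2-en-4-yn-1-ol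
Product: 19 (2E)-3-methyl-5-[(4R)-2,6,6-trimethyl-4-(triethylsilyloxy)cyclohex-1-en-1-yl]pent-2-en-4-yn-1-ol
Conditions: Pd(PPh3)4 (cat.), CuI (cat.), i-Pr2NH, DMF, rt
Reagents that add atoms: none
Why: Sonogashira coupling of the enol triflate with the terminal alkyne should form C6–C7 with the (E)-enyne geometry of 18 retained, a reaction type established for 2,6,6-trimethylcyclohexenyl triflates.

Step 11
Reactants: 19 (2E)-3-methyl-5-[(4R)-2,6,6-trimethyl-4-(triethylsilyloxy)cyclohex-1-en-1-yl]pent-2-en-4-yn-1-ol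
Product: 20 {(2E)-5-[(4R)-4-hydroxy-2,6,6-trimethylcyclohex-1-en-1-yl]-3-methylpent-2-en-4-yn-1-yl}triphenylphosphonium bromide
Conditions: Ph3P·HBr, MeOH, 0 °C → rt
Reagents that add atoms: triphenylphosphine hydrobromide, [Br-].c1ccc(cc1)[PH+](c1ccccc1)c1ccccc1
Why: Displacement of the protonated primary allylic hydroxyl by PPh3 (the classical preparation of C15 Wittig salts) should give the phosphonium salt, while the same acid in methanol solvolyses the triethylsilyl ether.

Step 12
Reactants: 18 (2E)-3-methylpent-2-en-4-yn-1-ol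
Product: 21 (2E)-3-methylpenta-2,4-dien-1-ol
Conditions: H2 (1 atm), Pd/CaCO3 poisoned with Pb(OAc)2, quinoline, EtOAc, rt
Reagents that add atoms: none
Why: Lindlar semihydrogenation should stop at the vinyl stage for a terminal alkyne and leave the trisubstituted (E)-double bond unchanged.

Step 13
Reactants: 21 (2E)-3-methylpenta-2,4-dien-1-ol; 17 (4R)-2,6,6-trimethyl-4-(triethylsilyloxy)cyclohex-1-en-1-yl trifluoromethanesulfonate
Product: 23 (2E)-3-methyl-5-[(4R)-2,6,6-trimethyl-4-(triethylsilyloxy)cyclohex-1-en-1-yl]pent-2-en-1-ol, via alkylborane 22 (not isolated)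
Conditions: 9-BBN (2.1 equiv), THF, 0 °C → rt; then 17, PdCl2(dppf) (cat.), AsPh3, Cs2CO3, DMF/H2O, 50 °C
Reagents that add atoms: none
Why: 9-BBN should hydroborate only the terminal vinyl group of the diene in the anti-Markovnikov sense (the first equivalent is taken up by the hydroxyl), and B-alkyl Suzuki–Miyaura coupling with the enol triflate should then form the C6'–C7' bond with the (E)-C9'=C10' geometry already in place.

Step 14
Reactants: 23 (2E)-3-methyl-5-[(4R)-2,6,6-trimethyl-4-(triethylsilyloxy)cyclohex-1-en-1-yl]pent-2-en-1-ol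
Product: 24 {(2E)-5-[(4R)-4-hydroxy-2,6,6-trimethylcyclohex-1-en-1-yl]-3-methylpent-2-en-1-yl}triphenylphosphonium bromide
Conditions: Ph3P·HBr, MeOH, 0 °C → rt
Reagents that add atoms: triphenylphosphine hydrobromide, [Br-].c1ccc(cc1)[PH+](c1ccccc1)c1ccccc1
Why: As in step 11, PPh3 should displace the protonated primary allylic hydroxyl with retention of the geranyl-type (E)-geometry while the triethylsilyl ether is solvolysed.

Step 15
Reactants: 24 {(2E)-5-[(4R)-4-hydroxy-2,6,6-trimethylcyclohex-1-en-1-yl]-3-methylpent-2-en-1-yl}triphenylphosphonium bromide; 25 (2E,4E,6E)-2,7-dimethylocta-2,4,6-trienedial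
Product: 26 (2E,4E,6E,8E,10E)-13-[(4R)-4-hydroxy-2,6,6-trimethylcyclohex-1-en-1-yl]-2,7,11-trimethyltrideca-2,4,6,8,10-pentaenal
Conditions: NaOMe, MeOH/CH2Cl2, 0 °C → rt, 25 in excess (2 equiv); then heptane, 80 °C
Reagents that add atoms: none
Why: Wittig olefination of the allylic ylide with one formyl group of the excess dialdehyde should stop at the mono-adduct, which is a more conjugated and less electrophilic aldehyde, and the hindered 11'Z isomer is expected to relax thermally to E.

Step 16
Reactants: 20 {(2E)-5-[(4R)-4-hydroxy-2,6,6-trimethylcyclohex-1-en-1-yl]-3-methylpent-2-en-4-yn-1-yl}triphenylphosphonium bromide; 26 (2E,4E,6E,8E,10E)-13-[(4R)-4-hydroxy-2,6,6-trimethylcyclohex-1-en-1-yl]-2,7,11-trimethyltrideca-2,4,6,8,10-pentaenal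
Product: 27 (all-E)-(3R,3'R)-7,8-didehydro-7',8'-dihydro-β,β-carotene-3,3'-diol (CNP0178054.1)
Conditions: NaOMe, MeOH/CH2Cl2, 0 °C → rt, dark, argon
Reagents that add atoms: none
Why: The second Wittig olefination should form C11=C12 and complete the C40 chain under mild base, so that the free hydroxyls, the enyne and the (9E) geometry persist; E is expected to predominate and minor Z isomers would be removed by crystallisation.

## Compound list

1 | (4R)-4-benzyl-3-propanoyl-1,3-oxazolidin-2-one | CCC(=O)N1[C@H](Cc2ccccc2)COC1=O | starting material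
2 | allyl iodide | C=CCI | starting material
3 | sodium (Z)-enolate of 1 | C/C=C(\[O-])N1[C@H](Cc2ccccc2)COC1=O.[Na+] | intermediate (not isolated)
4 | (4R)-4-benzyl-3-[(2S)-2-methylpent-4-enoyl]-1,3-oxazolidin-2-one | C=CC[C@H](C)C(=O)N1[C@H](Cc2ccccc2)COC1=O | intermediate
5 | (2S)-N-methoxy-N,2-dimethylpent-4-enamide | C=CC[C@H](C)C(=O)N(C)OC | intermediate
6 | isopropenylmagnesium bromide | CC(=C)[Mg]Br | starting material
7 | bromomagnesium hemiaminal from 5 and 6 | C=CC[C@H](C)C(O[Mg]Br)(N(C)OC)C(C)=C | intermediate (not isolated)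
8 | (4S)-2,4-dimethylhepta-1,6-dien-3-one | C=CC[C@H](C)C(=O)C(C)=C | intermediate
9 | {[(4S)-2,4-dimethylhepta-2,6-dien-3-yl]oxy}dimethyl(phenyl)silane | C=CC[C@H](C)C(O[Si](C)(C)c1ccccc1)=C(C)C | intermediate
10 | {[2,2-dimethyl-1-[(2S)-pent-4-en-2-yl]cyclopropyl]oxy}dimethyl(phenyl)silane | C=CC[C@H](C)C1(O[Si](C)(C)c2ccccc2)CC1(C)C | intermediate
11 | secondary ozonide (1,2,4-trioxolane) of 10 | C1OC(C[C@H](C)C2(O[Si](C)(C)c3ccccc3)CC2(C)C)OO1 | intermediate (not isolated)
12 | (3S)-3-{1-[dimethyl(phenyl)silyloxy]-2,2-dimethylcyclopropyl}butanal | O=CC[C@H](C)C1(O[Si](C)(C)c2ccccc2)CC1(C)C | intermediate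
13 | trichlorotitanium alkoxide of 14 | CC1(C)C[C@H](O[Ti](Cl)(Cl)Cl)C[C@H](C)C1=O | intermediate (not isolated)
14 | (4R,6S)-4-hydroxy-2,2,6-trimethylcyclohexan-1-one | CC1(C)C[C@H](O)C[C@H](C)C1=O | intermediate
15 | (4R,6S)-2,2,6-trimethyl-4-(triethylsilyloxy)cyclohexan-1-one | CC1(C)C[C@H](O[Si](CC)(CC)CC)C[C@H](C)C1=O | intermediate
16 | lithium enolate of 15 | CC1=C([O-])C(C)(C)C[C@H](O[Si](CC)(CC)CC)C1.[Li+] | intermediate (not isolated)
17 | (4R)-2,6,6-trimethyl-4-(triethylsilyloxy)cyclohex-1-en-1-yl trifluoromethanesulfonate | CC1=C(OS(=O)(=O)C(F)(F)F)C(C)(C)C[C@H](O[Si](CC)(CC)CC)C1 | intermediate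
18 | (2E)-3-methylpent-2-en-4-yn-1-ol | C#C/C(C)=C/CO | starting material
19 | (2E)-3-methyl-5-[(4R)-2,6,6-trimethyl-4-(triethylsilyloxy)cyclohex-1-en-1-yl]pent-2-en-4-yn-1-ol | CC1=C(C#C/C(C)=C/CO)C(C)(C)C[C@H](O[Si](CC)(CC)CC)C1 | intermediate
20 | {(2E)-5-[(4R)-4-hydroxy-2,6,6-trimethylcyclohex-1-en-1-yl]-3-methylpent-2-en-4-yn-1-yl}triphenylphosphonium bromide | CC1=C(C#C/C(C)=C/C[P+](c2ccccc2)(c2ccccc2)c2ccccc2)C(C)(C)C[C@H](O)C1.[Br-] | intermediate
21 | (2E)-3-methylpenta-2,4-dien-1-ol | C=C/C(C)=C/CO | intermediate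
22 | 9-[(3E)-5-(9-borabicyclo[3.3.1]nonan-9-yloxy)-3-methylpent-3-en-1-yl]-9-borabicyclo[3.3.1]nonane | B1(CC/C(C)=C/COB2C3CCCC2CCC3)C2CCCC1CCC2 | intermediate (not isolated)
23 | (2E)-3-methyl-5-[(4R)-2,6,6-trimethyl-4-(triethylsilyloxy)cyclohex-1-en-1-yl]pent-2-en-1-ol | CC1=C(CC/C(C)=C/CO)C(C)(C)C[C@H](O[Si](CC)(CC)CC)C1 | intermediate
24 | {(2E)-5-[(4R)-4-hydroxy-2,6,6-trimethylcyclohex-1-en-1-yl]-3-methylpent-2-en-1-yl}triphenylphosphonium bromide | CC1=C(CC/C(C)=C/C[P+](c2ccccc2)(c2ccccc2)c2ccccc2)C(C)(C)C[C@H](O)C1.[Br-] | intermediate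
25 | (2E,4E,6E)-2,7-dimethylocta-2,4,6-trienedial | O=C/C(C)=C/C=C/C=C(C)/C=O | starting material
26 | (2E,4E,6E,8E,10E)-13-[(4R)-4-hydroxy-2,6,6-trimethylcyclohex-1-en-1-yl]-2,7,11-trimethyltrideca-2,4,6,8,10-pentaenal | CC1=C(CC/C(C)=C/C=C/C(C)=C/C=C/C=C(C)/C=O)C(C)(C)C[C@H](O)C1 | intermediate
27 | (all-E)-(3R,3'R)-7,8-didehydro-7',8'-dihydro-β,β-carotene-3,3'-diol | CC1=C(C#C/C(C)=C/C=C/C(C)=C/C=C/C=C(C)/C=C/C=C(\C)CCC2=C(C)C[C@@H](O)CC2(C)C)C(C)(C)C[C@H](O)C1 | target

## Step count and risks

Total step count: 16. Longest linear sequence: 13 steps (steps 1–9, 13, 14, 15, 16).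

**1. Step 7.** The Lewis acid-activated aldehyde may be consumed by intermolecular aldol oligomerisation, or protodesilylative opening of the cyclopropane to the tert-butyl ketone may outrun C–C bond formation. Weak facial discrimination would also erode the 3,5-cis (3R) selectivity. The fallback sets out from 12 and returns at 14. N-Iodosuccinimide (CH2Cl2, 0 °C) would open the siloxycyclopropane at its CH2 carbon, the known halogenative ring opening of siloxycyclopropanes to β-halo ketones, to give (3S)-6-iodo-3,5,5-trimethyl-4-oxohexanal F1. An intramolecular alkyl iodide–aldehyde coupling of the Nozaki–Hiyama–Takai type (CrCl2, catalytic cobalt phthalocyanine Co(C32H16N8), DMF), in which alkylchromium species add to aldehydes but not to ketones, would then close the same C2–C3 bond under the same chair control and give 14.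

**2. Step 13.** Oxidative addition and transmetalation at the doubly flanked, tetrasubstituted triflate may be slow, so that protodeboronation and β-hydride elimination of the alkylpalladium species compete; hydroboration of the diene may also go beyond the terminal vinyl group. The fallback sets out from 17 and returns at 23. Heck reaction of 17 with methyl vinyl ketone (Pd(OAc)2, PPh3, Et3N, DMF) would give (3E)-4-[(4R)-2,6,6-trimethyl-4-(triethylsilyloxy)cyclohex-1-en-1-yl]but-3-en-2-one F2. Conjugate reduction of the enone with [(Ph3P)CuH]6 would give 4-[(4R)-2,6,6-trimethyl-4-(triethylsilyloxy)cyclohex-1-en-1-yl]butan-2-one F3. Horner–Wadsworth–Emmons reaction with triethyl phosphonoacetate (NaH, THF) would give, after removal of the 2Z isomer, ethyl (2E)-3-methyl-5-[(4R)-2,6,6-trimethyl-4-(triethylsilyloxy)cyclohex-1-en-1-yl]pent-2-enoate F4, and reduction with i-Bu2AlH would give 23.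

**3. Step 16.** The enyne-conjugated allylic ylide may isomerise (loss of the 9E geometry), and E/Z control at the new C11=C12 bond may be poor. The fallback reverses the polarity of the last olefination; it sets out from 19 and 26 and returns at 27. MnO2 would oxidise 19 to (2E)-3-methyl-5-[(4R)-2,6,6-trimethyl-4-(triethylsilyloxy)cyclohex-1-en-1-yl]pent-2-en-4-ynal F5, a geometrically fixed enynal. NaBH4 would reduce 26 to (2E,4E,6E,8E,10E)-13-[(4R)-4-hydroxy-2,6,6-trimethylcyclohex-1-en-1-yl]-2,7,11-trimethyltrideca-2,4,6,8,10-pentaen-1-ol F6, and Ph3P·HBr in MeOH would convert it into [(2E,4E,6E,8E,10E)-13-[(4R)-4-hydroxy-2,6,6-trimethylcyclohex-1-en-1-yl]-2,7,11-trimethyltrideca-2,4,6,8,10-pentaen-1-yl]triphenylphosphonium bromide F7. Wittig reaction of F7 with F5 (NaOMe, MeOH/CH2Cl2) would give the 3-O-triethylsilyl ether of the target F8, and Bu4NF (THF, 0 °C) would give 27.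

## Further compounds

F1 | step 7 | (3S)-6-iodo-3,5,5-trimethyl-4-oxohexanal | O=CC[C@H](C)C(=O)C(C)(C)CI
F2 | step 13 | (3E)-4-[(4R)-2,6,6-trimethyl-4-(triethylsilyloxy)cyclohex-1-en-1-yl]but-3-en-2-one | CC1=C(/C=C/C(C)=O)C(C)(C)C[C@H](O[Si](CC)(CC)CC)C1
F3 | step 13 | 4-[(4R)-2,6,6-trimethyl-4-(triethylsilyloxy)cyclohex-1-en-1-yl]butan-2-one | CC1=C(CCC(C)=O)C(C)(C)C[C@H](O[Si](CC)(CC)CC)C1
F4 | step 13 | ethyl (2E)-3-methyl-5-[(4R)-2,6,6-trimethyl-4-(triethylsilyloxy)cyclohex-1-en-1-yl]pent-2-enoate | CC1=C(CC/C(C)=C/C(=O)OCC)C(C)(C)C[C@H](O[Si](CC)(CC)CC)C1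
F5 | step 16 | (2E)-3-methyl-5-[(4R)-2,6,6-trimethyl-4-(triethylsilyloxy)cyclohex-1-en-1-yl]pent-2-en-4-ynal | CC1=C(C#C/C(C)=C/C=O)C(C)(C)C[C@H](O[Si](CC)(CC)CC)C1
F6 | step 16 | (2E,4E,6E,8E,10E)-13-[(4R)-4-hydroxy-2,6,6-trimethylcyclohex-1-en-1-yl]-2,7,11-trimethyltrideca-2,4,6,8,10-pentaen-1-ol | CC1=C(CC/C(C)=C/C=C/C(C)=C/C=C/C=C(C)/CO)C(C)(C)C[C@H](O)C1
F7 | step 16 | [(2E,4E,6E,8E,10E)-13-[(4R)-4-hydroxy-2,6,6-trimethylcyclohex-1-en-1-yl]-2,7,11-trimethyltrideca-2,4,6,8,10-pentaen-1-yl]triphenylphosphonium bromide | CC1=C(CC/C(C)=C/C=C/C(C)=C/C=C/C=C(C)/C[P+](c2ccccc2)(c2ccccc2)c2ccccc2)C(C)(C)C[C@H](O)C1.[Br-]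
F8 | step 16 | (all-E)-(3R,3'R)-3-(triethylsilyloxy)-7,8-didehydro-7',8'-dihydro-β,β-caroten-3'-ol | CC1=C(C#C/C(C)=C/C=C/C(C)=C/C=C/C=C(C)/C=C/C=C(\C)CCC2=C(C)C[C@@H](O)CC2(C)C)C(C)(C)C[C@H](O[Si](CC)(CC)CC)C1
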